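## Retrosynthetic overview

1. The target comes from its tri-O-benzyl ether; global hydrogenolysis is the last step.
2. Ring C (pyranone of the A/C/B flavanone) is closed last. Its O1–C2 bond comes from a catalyst-controlled oxa-Michael addition; its C2–C3 bond comes from a Knoevenagel-type aldol condensation that joins the biaryl flavanone aldehyde to the ring A aroylacetate (key fragment union), followed by loss of the ester.
3. Ring F (pyranone of the D/F/E flavanone) is closed before that by the same aldol condensation, oxa-Michael addition and decarboxylation, between the biaryl aroylacetate and 4-(benzyloxy)benzaldehyde.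
4. The biaryl bond (ring B C3 to ring D C6) is made by Suzuki coupling of an iodinated, differentially protected phloroacetophenone with (5-formyl-2-methoxyphenyl)boronic acid, before any stereocentre exists.
5. Both aroylacetates come from 2',6'-dihydroxy-4'-methoxyacetophenone by O-Boc formation and anionic O-to-C Boc transfer. Ring order: biaryl, then ring F, then ring C.

Assumption (ring letters): rings A/C/B are the flavanone carrying the 4-methoxyphenyl ring; rings D/F/E are the 6-aryl flavanone carrying the 4-hydroxyphenyl ring.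
Assumption (axis): the biaryl axis has three small ortho substituents and is taken as freely rotating, so only the two C2 centres (both S) need control.
Assumption (catalyst sense): the thiourea from 9-amino-9-deoxy-epi-quinidine is taken to give the 2S series; this is checked by CD on the first flavanone made, and the epi-quinine-derived pseudoenantiomer is used instead if the sense is reversed.

## Route

Step 1
Reactants: 1 1-(2,6-dihydroxy-4-methoxyphenyl)ethanone
Product: 2 1-[2-(benzyloxy)-6-hydroxy-4-methoxyphenyl]ethanone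
Conditions: BnBr (1.05 equiv), K2CO3 (1.2 equiv), acetone, reflux
Reagents that add atoms: benzyl bromide, BrCc1ccccc1
Why: Williamson etherification stops at the monoether because the second hydroxyl is then locked in a hydrogen bond to the ketone and is far less nucleophilic.

Step 2
Reactants: 2 1-[2-(benzyloxy)-6-hydroxy-4-methoxyphenyl]ethanone
Product: 3 2-acetyl-3-(benzyloxy)-5-methoxyphenyl tert-butyl carbonate
Conditions: Boc2O (1.3 equiv), DMAP (10 mol %), iPr2NEt (1.5 equiv), CH2Cl2, rt
Reagents that add atoms: di-tert-butyl dicarbonate, CC(C)(C)OC(=O)OC(=O)OC(C)(C)C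
Why: DMAP-catalysed O-acylation with Boc2O turns the chelated phenol into an aryl tert-butyl carbonate, which is both a protecting group and the source of the ester carbon.

Step 3
Reactants: 3 2-acetyl-3-(benzyloxy)-5-methoxyphenyl tert-butyl carbonate
Product: 4 tert-butyl 3-[2-(benzyloxy)-6-hydroxy-4-methoxyphenyl]-3-oxopropanoate
Conditions: LiN(SiMe3)2 (2.3 equiv), THF, −78 to −20 °C; then aq NH4Cl
Reagents that add atoms: none
Why: Baker–Venkataraman-type anionic O-to-C acyl transfer (an intramolecular Claisen condensation): the ketone enolate attacks the neighbouring carbonate through a six-membered transition state, phenoxide rather than tert-butoxide is expelled, and the second equivalent of base stores the β-keto ester as its enolate while the bulky ester resists lactonisation to a hydroxycoumarin.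

Step 4
Reactants: 1 1-(2,6-dihydroxy-4-methoxyphenyl)ethanone
Product: 5 1-[2-hydroxy-4-methoxy-6-(methoxymethoxy)phenyl]ethanone
Conditions: MOMCl (1.1 equiv), iPr2NEt (1.5 equiv), CH2Cl2, 0 °C to rt
Reagents that add atoms: chloromethyl methyl ether, COCCl
Why: Selective mono-MOM etherification for the same hydrogen-bonding reason as in step 1, giving a temporary group on the oxygen that must later become the ring F oxygen.

Step 5
Reactants: 5 1-[2-hydroxy-4-methoxy-6-(methoxymethoxy)phenyl]ethanone
Product: 6 1-[2-hydroxy-3-iodo-4-methoxy-6-(methoxymethoxy)phenyl]ethanone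
Conditions: NIS (1.05 equiv), MeCN, 0 °C to rt, dark
Reagents that add atoms: N-iodosuccinimide, O=C1CCC(=O)N1I
Why: Electrophilic aromatic iodination of 2-hydroxy-4,6-dialkoxyacetophenones goes ortho to the free, chelated hydroxyl (the carbon between OH and OMe), and neutral NIS leaves the MOM acetal intact.

Step 6
Reactants: 6 1-[2-hydroxy-3-iodo-4-methoxy-6-(methoxymethoxy)phenyl]ethanone
Product: 7 1-[2-(benzyloxy)-3-iodo-4-methoxy-6-(methoxymethoxy)phenyl]ethanone
Conditions: BnBr (1.5 equiv), K2CO3 (2.5 equiv), DMF, 60 °C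
Reagents that add atoms: benzyl bromide, BrCc1ccccc1
Why: Williamson benzylation of the remaining hindered, chelated phenol needs DMF and gentle heating but has no competing nucleophile, and it fixes the oxygen next to the future biaryl bond as the non-cyclising one.

Step 7
Reactants: 7 1-[2-(benzyloxy)-3-iodo-4-methoxy-6-(methoxymethoxy)phenyl]ethanone; 8 (5-formyl-2-methoxyphenyl)boronic acid
Product: 9 3-[3-acetyl-2-(benzyloxy)-6-methoxy-4-(methoxymethoxy)phenyl]-4-methoxybenzaldehyde
Conditions: 8 (1.5 equiv), Pd(OAc)2 (5 mol %), SPhos (10 mol %), K3PO4 (3 equiv), toluene/H2O 10:1, 90 °C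
Reagents that add atoms: none
Why: Suzuki–Miyaura coupling, in which the SPhos-ligated zerovalent palladium catalyst formed in the flask copes with the di-ortho-substituted electron-rich iodide and the tri-ortho-substituted biaryl, while aqueous phosphate is too weak a base to start a Claisen–Schmidt reaction between the hindered acetyl group and the aldehyde.

Step 8
Reactants: 9 3-[3-acetyl-2-(benzyloxy)-6-methoxy-4-(methoxymethoxy)phenyl]-4-methoxybenzaldehyde
Product: 10 3-[3-acetyl-2-(benzyloxy)-4-hydroxy-6-methoxyphenyl]-4-methoxybenzaldehyde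
Conditions: 3 M aq HCl, THF, 50 °C
Reagents that add atoms: none
Why: Acid-catalysed hydrolysis of the MOM acetal frees the phenol, and the benzyl ether, aryl methyl ethers, ketone and aldehyde are inert to dilute acid.

Step 9
Reactants: 10 3-[3-acetyl-2-(benzyloxy)-4-hydroxy-6-methoxyphenyl]-4-methoxybenzaldehyde
Product: 11 1-{2-(benzyloxy)-3-[5-(1,3-dioxolan-2-yl)-2-methoxyphenyl]-6-hydroxy-4-methoxyphenyl}ethanone
Conditions: HOCH2CH2OH (5 equiv), PPTS (10 mol %), toluene, reflux, Dean–Stark
Reagents that add atoms: ethylene glycol, OCCO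
Why: Chemoselective acetalisation: the aldehyde forms the dioxolane under azeotropic removal of water while the di-ortho-substituted, hydrogen-bonded aryl ketone does not react, so the aldehyde is masked before enolate chemistry.

Step 10
Reactants: 11 1-{2-(benzyloxy)-3-[5-(1,3-dioxolan-2-yl)-2-methoxyphenyl]-6-hydroxy-4-methoxyphenyl}ethanone
Product: 12 2-acetyl-3-(benzyloxy)-4-[5-(1,3-dioxolan-2-yl)-2-methoxyphenyl]-5-methoxyphenyl tert-butyl carbonate
Conditions: Boc2O (1.3 equiv), DMAP (10 mol %), iPr2NEt (1.5 equiv), CH2Cl2, rt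
Reagents that add atoms: di-tert-butyl dicarbonate, CC(C)(C)OC(=O)OC(=O)OC(C)(C)C
Why: DMAP-catalysed carbonate formation as in step 2; the basic conditions leave the dioxolane untouched.

Step 11
Reactants: 12 2-acetyl-3-(benzyloxy)-4-[5-(1,3-dioxolan-2-yl)-2-methoxyphenyl]-5-methoxyphenyl tert-butyl carbonate
Product: 13 tert-butyl 3-{2-(benzyloxy)-3-[5-(1,3-dioxolan-2-yl)-2-methoxyphenyl]-6-hydroxy-4-methoxyphenyl}-3-oxopropanoate
Conditions: LiN(SiMe3)2 (2.3 equiv), THF, −78 to −20 °C; then aq NH4Cl
Reagents that add atoms: none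
Why: The same anionic O-to-C Boc transfer as in step 3 (intramolecular Claisen condensation), already rehearsed on the simpler ring A fragment, with the dioxolane keeping the aldehyde away from the enolate.

Step 12
Reactants: 13 tert-butyl 3-{2-(benzyloxy)-3-[5-(1,3-dioxolan-2-yl)-2-methoxyphenyl]-6-hydroxy-4-methoxyphenyl}-3-oxopropanoate; 14 4-(benzyloxy)benzaldehyde
Product: 15 tert-butyl 2-{2-(benzyloxy)-3-[5-(1,3-dioxolan-2-yl)-2-methoxyphenyl]-6-hydroxy-4-methoxybenzoyl}-3-[4-(benzyloxy)phenyl]prop-2-enoate (E/Z mixture, used as such)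
Conditions: 14 (1.2 equiv), piperidine (20 mol %), AcOH (20 mol %), 4 Å MS, toluene, rt
Reagents that add atoms: none
Why: Knoevenagel-type aldol condensation of the doubly activated methylene with the aromatic aldehyde under piperidinium acetate catalysis, water being taken up by the sieves, and the hydrogen-bonded phenol does not add to the new alkene at room temperature without a stronger catalyst.

Step 13
Reactants: 15 tert-butyl 2-{2-(benzyloxy)-3-[5-(1,3-dioxolan-2-yl)-2-methoxyphenyl]-6-hydroxy-4-methoxybenzoyl}-3-[4-(benzyloxy)phenyl]prop-2-enoate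
Product: 19 3-{(2S)-5-(benzyloxy)-2-[4-(benzyloxy)phenyl]-7-methoxy-4-oxochroman-6-yl}-4-methoxybenzaldehyde, via tert-butyl chromanone-3-carboxylate 16 (not isolated), via chromanone-3-carboxylic acid 17 (not isolated), via dioxolane-protected flavanone 18 (not isolated)
Conditions: 1-[3,5-bis(trifluoromethyl)phenyl]-3-(9-deoxy-epi-quinidin-9-yl)thiourea (10 mol %), toluene, −25 °C; then TsOH·H2O (0.5 equiv), 80 °C; then 1 M aq HCl, THF, rt
Reagents that add atoms: water, O
Why: Bifunctional thiourea–tertiary amine catalysis of an intramolecular oxa-Michael addition (the thiourea binds the β-keto ester, the quinuclidine delivers the phenol to one face of the alkylidene) sets C2 of ring F as S with about 90% ee expected by analogy with simpler alkylidene β-keto esters, after which acid removes isobutene, the β-keto acid loses CO2 and aqueous acid frees the aldehyde; the product is recrystallised or passed over a chiral phase to at least 98% ee.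

Step 14
Reactants: 19 3-{(2S)-5-(benzyloxy)-2-[4-(benzyloxy)phenyl]-7-methoxy-4-oxochroman-6-yl}-4-methoxybenzaldehyde; 4 tert-butyl 3-[2-(benzyloxy)-6-hydroxy-4-methoxyphenyl]-3-oxopropanoate
Product: 20 tert-butyl 2-[2-(benzyloxy)-6-hydroxy-4-methoxybenzoyl]-3-(3-{(2S)-5-(benzyloxy)-2-[4-(benzyloxy)phenyl]-7-methoxy-4-oxochroman-6-yl}-4-methoxyphenyl)prop-2-enoate (E/Z mixture, used as such)
Conditions: 4 (1.1 equiv), piperidine (20 mol %), AcOH (20 mol %), 4 Å MS, toluene, rt
Reagents that add atoms: none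
Why: Second Knoevenagel-type aldol condensation, the fragment union that creates the C2–C3 bond of ring C, and the buffered amine at room temperature is too weak to enolise the finished flavanone and open it, so its S centre is kept.

Step 15
Reactants: 20 tert-butyl 2-[2-(benzyloxy)-6-hydroxy-4-methoxybenzoyl]-3-(3-{(2S)-5-(benzyloxy)-2-[4-(benzyloxy)phenyl]-7-methoxy-4-oxochroman-6-yl}-4-methoxyphenyl)prop-2-enoate
Product: 23 (2S)-5-(benzyloxy)-2-(3-{(2S)-5-(benzyloxy)-2-[4-(benzyloxy)phenyl]-7-methoxy-4-oxochroman-6-yl}-4-methoxyphenyl)-7-methoxychroman-4-one, via tert-butyl chromanone-3-carboxylate 21 (not isolated), via chromanone-3-carboxylic acid 22 (not isolated)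
Conditions: 1-[3,5-bis(trifluoromethyl)phenyl]-3-(9-deoxy-epi-quinidin-9-yl)thiourea (10 mol %), toluene, −25 °C; then TsOH·H2O (0.5 equiv), 80 °C
Reagents that add atoms: none
Why: The same catalyst-controlled oxa-Michael addition sets C2 of ring C as S independently of the remote centre and acid-mediated loss of isobutene and CO2 follows; because both centres come from the same catalyst, wrong-face addition ends up mainly in diastereomers that are removed by chromatography or crystallisation, which raises the enantiomeric purity of the S,S product.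

Step 16
Reactants: 23 (2S)-5-(benzyloxy)-2-(3-{(2S)-5-(benzyloxy)-2-[4-(benzyloxy)phenyl]-7-methoxy-4-oxochroman-6-yl}-4-methoxyphenyl)-7-methoxychroman-4-one
Product: 24 (2S)-5-hydroxy-2-{3-[(2S)-5-hydroxy-2-(4-hydroxyphenyl)-7-methoxy-4-oxochroman-6-yl]-4-methoxyphenyl}-7-methoxychroman-4-one
Conditions: H2 (1 atm), Pd/C (10 wt %), EtOAc/MeOH 1:1, rt
Reagents that add atoms: none
Why: Catalytic hydrogenolysis cleaves the three aryl benzyl ethers under neutral conditions, so the 4-hydroxyphenyl flavanone, which racemises through a quinone methide in base, never meets base, and the hydrogen-bonded aryl ketones are not reduced at one atmosphere.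

## Compound list

1 | 1-(2,6-dihydroxy-4-methoxyphenyl)ethanone | CC(=O)c1c(O)cc(OC)cc1O | starting material
2 | 1-[2-(benzyloxy)-6-hydroxy-4-methoxyphenyl]ethanone | CC(=O)c1c(O)cc(OC)cc1OCc1ccccc1 | intermediate
3 | 2-acetyl-3-(benzyloxy)-5-methoxyphenyl tert-butyl carbonate | CC(=O)c1c(OCc2ccccc2)cc(OC)cc1OC(=O)OC(C)(C)C | intermediate
4 | tert-butyl 3-[2-(benzyloxy)-6-hydroxy-4-methoxyphenyl]-3-oxopropanoate | CC(C)(C)OC(=O)CC(=O)c1c(O)cc(OC)cc1OCc1ccccc1 | intermediate
5 | 1-[2-hydroxy-4-methoxy-6-(methoxymethoxy)phenyl]ethanone | CC(=O)c1c(O)cc(OC)cc1OCOC | intermediate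
6 | 1-[2-hydroxy-3-iodo-4-methoxy-6-(methoxymethoxy)phenyl]ethanone | CC(=O)c1c(O)c(I)c(OC)cc1OCOC | intermediate
7 | 1-[2-(benzyloxy)-3-iodo-4-methoxy-6-(methoxymethoxy)phenyl]ethanone | CC(=O)c1c(OCc2ccccc2)c(I)c(OC)cc1OCOC | intermediate
8 | (5-formyl-2-methoxyphenyl)boronic acid | COc1ccc(C=O)cc1B(O)O | starting material
9 | 3-[3-acetyl-2-(benzyloxy)-6-methoxy-4-(methoxymethoxy)phenyl]-4-methoxybenzaldehyde | CC(=O)c1c(OCc2ccccc2)c(-c2cc(C=O)ccc2OC)c(OC)cc1OCOC | intermediate
10 | 3-[3-acetyl-2-(benzyloxy)-4-hydroxy-6-methoxyphenyl]-4-methoxybenzaldehyde | CC(=O)c1c(OCc2ccccc2)c(-c2cc(C=O)ccc2OC)c(OC)cc1O | intermediate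
11 | 1-{2-(benzyloxy)-3-[5-(1,3-dioxolan-2-yl)-2-methoxyphenyl]-6-hydroxy-4-methoxyphenyl}ethanone | CC(=O)c1c(OCc2ccccc2)c(-c2cc(C3OCCO3)ccc2OC)c(OC)cc1O | intermediate
12 | 2-acetyl-3-(benzyloxy)-4-[5-(1,3-dioxolan-2-yl)-2-methoxyphenyl]-5-methoxyphenyl tert-butyl carbonate | CC(=O)c1c(OCc2ccccc2)c(-c2cc(C3OCCO3)ccc2OC)c(OC)cc1OC(=O)OC(C)(C)C | intermediate
13 | tert-butyl 3-{2-(benzyloxy)-3-[5-(1,3-dioxolan-2-yl)-2-methoxyphenyl]-6-hydroxy-4-methoxyphenyl}-3-oxopropanoate | CC(C)(C)OC(=O)CC(=O)c1c(OCc2ccccc2)c(-c2cc(C3OCCO3)ccc2OC)c(OC)cc1O | intermediate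
14 | 4-(benzyloxy)benzaldehyde | O=Cc1ccc(OCc2ccccc2)cc1 | starting material
15 | tert-butyl 2-{2-(benzyloxy)-3-[5-(1,3-dioxolan-2-yl)-2-methoxyphenyl]-6-hydroxy-4-methoxybenzoyl}-3-[4-(benzyloxy)phenyl]prop-2-enoate (alkene geometry not defined) | CC(C)(C)OC(=O)C(=Cc1ccc(OCc2ccccc2)cc1)C(=O)c1c(OCc2ccccc2)c(-c2cc(C3OCCO3)ccc2OC)c(OC)cc1O | intermediate
16 | tert-butyl (2S)-5-(benzyloxy)-2-[4-(benzyloxy)phenyl]-6-[5-(1,3-dioxolan-2-yl)-2-methoxyphenyl]-7-methoxy-4-oxochromane-3-carboxylate (C3 epimers) | CC(C)(C)OC(=O)C1C(=O)c2c(OCc3ccccc3)c(-c3cc(C4OCCO4)ccc3OC)c(OC)cc2O[C@@H]1c1ccc(OCc2ccccc2)cc1 | intermediate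
17 | (2S)-5-(benzyloxy)-2-[4-(benzyloxy)phenyl]-6-[5-(1,3-dioxolan-2-yl)-2-methoxyphenyl]-7-methoxy-4-oxochromane-3-carboxylic acid (C3 epimers) | OC(=O)C1C(=O)c2c(OCc3ccccc3)c(-c3cc(C4OCCO4)ccc3OC)c(OC)cc2O[C@@H]1c1ccc(OCc2ccccc2)cc1 | intermediate
18 | (2S)-5-(benzyloxy)-2-[4-(benzyloxy)phenyl]-6-[5-(1,3-dioxolan-2-yl)-2-methoxyphenyl]-7-methoxychroman-4-one | O=C1C[C@@H](c2ccc(OCc3ccccc3)cc2)Oc2cc(OC)c(-c3cc(C4OCCO4)ccc3OC)c(OCc3ccccc3)c21 | intermediate
19 | 3-{(2S)-5-(benzyloxy)-2-[4-(benzyloxy)phenyl]-7-methoxy-4-oxochroman-6-yl}-4-methoxybenzaldehyde | O=Cc1ccc(OC)c(-c2c(OC)cc3c(c2OCc2ccccc2)C(=O)C[C@@H](c2ccc(OCc4ccccc4)cc2)O3)c1 | intermediate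
20 | tert-butyl 2-[2-(benzyloxy)-6-hydroxy-4-methoxybenzoyl]-3-(3-{(2S)-5-(benzyloxy)-2-[4-(benzyloxy)phenyl]-7-methoxy-4-oxochroman-6-yl}-4-methoxyphenyl)prop-2-enoate (alkene geometry not defined) | CC(C)(C)OC(=O)C(=Cc1ccc(OC)c(-c2c(OC)cc3c(c2OCc2ccccc2)C(=O)C[C@@H](c2ccc(OCc4ccccc4)cc2)O3)c1)C(=O)c1c(O)cc(OC)cc1OCc1ccccc1 | intermediate
21 | tert-butyl (2S)-5-(benzyloxy)-2-(3-{(2S)-5-(benzyloxy)-2-[4-(benzyloxy)phenyl]-7-methoxy-4-oxochroman-6-yl}-4-methoxyphenyl)-7-methoxy-4-oxochromane-3-carboxylate (C3 epimers) | COc1cc(OCc3ccccc3)c2c(c1)O[C@H](c1ccc(OC)c(-c3c(OC)cc4c(c3OCc3ccccc3)C(=O)C[C@@H](c3ccc(OCc5ccccc5)cc3)O4)c1)C(C(=O)OC(C)(C)C)C2=O | intermediate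
22 | (2S)-5-(benzyloxy)-2-(3-{(2S)-5-(benzyloxy)-2-[4-(benzyloxy)phenyl]-7-methoxy-4-oxochroman-6-yl}-4-methoxyphenyl)-7-methoxy-4-oxochromane-3-carboxylic acid (C3 epimers) | COc1cc(OCc3ccccc3)c2c(c1)O[C@H](c1ccc(OC)c(-c3c(OC)cc4c(c3OCc3ccccc3)C(=O)C[C@@H](c3ccc(OCc5ccccc5)cc3)O4)c1)C(C(=O)O)C2=O | intermediate
23 | (2S)-5-(benzyloxy)-2-(3-{(2S)-5-(benzyloxy)-2-[4-(benzyloxy)phenyl]-7-methoxy-4-oxochroman-6-yl}-4-methoxyphenyl)-7-methoxychroman-4-one | COc1cc(OCc3ccccc3)c2c(c1)O[C@H](c1ccc(OC)c(-c3c(OC)cc4c(c3OCc3ccccc3)C(=O)C[C@@H](c3ccc(OCc5ccccc5)cc3)O4)c1)CC2=O | intermediate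
24 | (2S)-5-hydroxy-2-{3-[(2S)-5-hydroxy-2-(4-hydroxyphenyl)-7-methoxy-4-oxochroman-6-yl]-4-methoxyphenyl}-7-methoxychroman-4-one | COc1cc(O)c2c(c1)O[C@H](c1ccc(OC)c(-c3c(OC)cc4c(c3O)C(=O)C[C@@H](c3ccc(O)cc3)O4)c1)CC2=O | target

## Step count and risks

Total steps: 16. Longest linear sequence: 13 steps (steps 4 to 13, then 14 to 16, from 1); steps 1 to 3 are the side branch to 4.

Three steps most likely to fail:

Step 5 (site of iodination). Attack para to the free hydroxyl (between OMe and OMOM) would put the biaryl bond on the wrong carbon; NOE from the remaining ring proton to both OMe and OCH2O identifies the right isomer. Fallback: set out from 1 and iodinate the symmetrical diol first (NIS, 1.0 equiv, MeCN, 0 °C), where only one monoiodide is possible, to give 1-(2,6-dihydroxy-3-iodo-4-methoxyphenyl)ethanone F1. MOMCl/iPr2NEt then protects the hydroxyl remote from iodine, the less hindered one, and the route is rejoined at 6. The regiochemical question thus becomes a steric choice between two hydroxyls instead of ortho against para substitution.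

Step 13 (first enantioselective ring closure; the same concerns hold for step 15). The substrate carries an extra ortho alkoxy group and a hindered biaryl that the catalyst system has not been shown to tolerate. Both the level and the sense of induction are assumed by analogy, and hot acid may erode ee or loosen the benzyl ether next to the ketone. Fallback: set out from 10 and heat with N,N-dimethylformamide dimethyl acetal in toluene at 90 °C to give the enaminone (2E)-1-[2-(benzyloxy)-3-(5-formyl-2-methoxyphenyl)-6-hydroxy-4-methoxyphenyl]-3-(dimethylamino)prop-2-en-1-one F2. HCl in CH2Cl2 closes it to the chromone 3-[5-(benzyloxy)-7-methoxy-4-oxo-4H-chromen-6-yl]-4-methoxybenzaldehyde F3. Asymmetric conjugate addition of 4-(benzyloxy)phenylboronic acid follows, catalysed by the divalent palladium salt Pd(OCOCF3)2 with the t-BuPyOx enantiomer that gives the 2S product ((R)-ligand expected by analogy with cyclic enones, confirmed by CD; NH4PF6, H2O, ClCH2CH2Cl, 60 °C). This comes back to the route at 19. The detour also makes steps 9 to 12 unnecessary, including the Boc transfer on the hindered biaryl.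

Step 16 (final hydrogenolysis). The two C2–O bonds are benzylic and could be cleaved to dihydrochalcones, and the benzyl ether flanked by the biaryl may be slow, inviting forcing conditions. Fallback: set out from 23 and come back directly at 24 by Lewis-acid debenzylation with BCl3 (6 equiv) and pentamethylbenzene (10 equiv) in CH2Cl2 at −78 °C. The non-chelated methyl ethers survive at this temperature and no hydrogen is present. The fallback makes no new compound (none F0).

Further compounds
F1 | step 5 | 1-(2,6-dihydroxy-3-iodo-4-methoxyphenyl)ethanone | CC(=O)c1c(O)cc(OC)c(I)c1O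
F2 | step 13 | (2E)-1-[2-(benzyloxy)-3-(5-formyl-2-methoxyphenyl)-6-hydroxy-4-methoxyphenyl]-3-(dimethylamino)prop-2-en-1-one | CN(C)/C=C/C(=O)c1c(OCc2ccccc2)c(-c2cc(C=O)ccc2OC)c(OC)cc1O
F3 | step 13 | 3-[5-(benzyloxy)-7-methoxy-4-oxo-4H-chromen-6-yl]-4-methoxybenzaldehyde | O=Cc1ccc(OC)c(-c2c(OC)cc3occc(=O)c3c2OCc2ccccc2)c1
F0 | step 16 | none | none
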